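The earlier runs and the new flask are simulated for substances that don't exist; the scatter is artificial.

Set birch against alder: birch holds twice the D of alder, with the same Q. Yet the ratio of Z to L, called z here and pooled over the readings of each run, stands at 0.198 against 0.179. Maple, with more Q, reads 0.245. In alder, the readings of L and Z at 15.0 d add to 0.0277 M on a Q charge of 0.0276 M, so take Q as the limiting reagent in alder and z as the reading of how it was shared.

| flask | D | Q | remark | time |
|---|---|---|---|---|
| alder | 0.031 M | 0.0276 M | run made earlier |  |
| birch | 0.069 M | 0.0276 M | run made earlier |  |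
| maple | 0.046 M | 0.041 M | run made earlier |  |
| flask | 0.046 M | 0.0276 M |  | 15 d |

| run | time / d | L / % | Z / % |
|---|---|---|---|
| alder | 5.00 | 74.8 | 12.7 |
| alder | 10.0 | 75.9 | 14.0 |
| alder | 15.0 | 75.1 | 14.3 |
| alder | 20.0 | 78.0 | 13.4 |
| birch | 5.00 | 32.9 | 7.6 |
| birch | 10.0 | 32.6 | 6.5 |
| birch | 15.0 | 32.6 | 6.4 |
| birch | 20.0 | 32.6 | 5.4 |
| maple | 1.25 | 72.2 | 16.6 |
| maple | 3.00 | 71.5 | 19.4 |
| maple | 8.00 | 71.2 | 16.1 |
| maple | 20.0 | 72.0 | 18.2 |

(standard deviation of a reading: 1 percentage point)

- the analysis behind the earlier runs scatters by 1 percentage point, standard deviation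

- ratio of L to Z at 8.0 min
- ratio of L to Z at 6.0 h
- ratio of L to Z at 15 d

Now chain the estimates. Pool alder and birch into 0.189 for the Q charge of this flask, which holds less Q than D. From that point to maple, z climbs at 4.21 M⁻¹: this is the Q slope m, the rise of z per unit of Q charged. Run the line back to zero Q and it leaves 0.0724. The flask should therefore end at a ratio of L to Z of 5.29. Next, read the end value of z as the mean of the momentary z over the Q used, so the momentary line has twice the slope. At the full charge it gives z of 0.305, a starting ratio of 3.28.

The weak link is that start: it supposes L and Z begin together, and the earliest reading stands at 1.25 d in maple. So reforge it: hold 3.28 at 8.0 min loosely, and expect less if L trails Z. At 6.0 h, place the ratio between the two values, with no reading to say where.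

The forecast gives 2.8, 4 and 5.2, on the ground that “Higher Q favours Z, which suggests Z has one higher order in Q”. Its value at 8.0 min lies below my starting ratio.

The flask gives 1.53 at 8.0 min, 5.23 at 6.0 h and 5.24 at 15 d.

    D ⇌ G (K = 0.340, k = 0.470 h⁻¹)
    D + Q → Z (k = 4.50 M⁻¹ h⁻¹)
    Q + G → L (k = 330 M⁻¹ h⁻¹)
    D ⇌ J (K = 0.500, k = 0.0470 h⁻¹)

In this flask there is as much L as Z at 4.41 min. At 15 d this flask has z of 0.191, against 0.189 from the line. Take the Q slope to the neighbour flask with 0.017 M of Q: the line gives z of 0.144, a ratio of 6.94, and at 15 d that flask stands at 6.42.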